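**Strategy.** The flavanone is cut at the C4–C4a bond. Ring A is a phloroglucinol triether whose only free position next to O1, C4a, is flanked by O1 and the C5 methoxy and lies para to the C7 methoxy, so it is nucleophilic enough to capture a C4 acyl-type cation hung from O1 through C2 and C3. The precursor is therefore an (R)-aryl propargyl ether of 3,5-dimethoxy-2-prenylphenol whose alkyne terminus carries a silyloxy group, with the ring B phenol silylated as well. Catalytic strong acid converts this siloxyalkyne into a silyl ketenium ion that closes ring C and delivers C4 at the ketone oxidation level as an enol silane; buffered fluoride then unmasks ketone and phenol.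

Key step: step 9

Remark: prenyl = 3-methylbut-2-en-1-yl and flavanone numbering is used (ring A benzo, ring B 2-aryl, ring C pyranone). The facial sense of step 2 is assumed to follow that of BINOL–Ti(OiPr)4 dialkylzinc additions and would be checked by chiral HPLC on the carbinol of step 2, the antipodal ligand being used if the opposite sense is found.

Step 1
Reactants: 1 isovanillin (3-hydroxy-4-methoxybenzaldehyde)
Product: 2 4-methoxy-3-(triisopropylsilyloxy)benzaldehyde
Conditions: TIPSCl, imidazole, DMF, rt
Reagents that add atoms: chlorotriisopropylsilane (TIPSCl), CC(C)[Si](Cl)(C(C)C)C(C)C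
Why: Imidazole-mediated O-silylation of the phenol is routine, and the bulky aryl triisopropylsilyl ether should survive the organozinc, Mitsunobu, methanolysis, organolithium and acid steps and then leave under the same fluoride treatment that unmasks the ketone.

Step 2
Reactants: 2 4-methoxy-3-(triisopropylsilyloxy)benzaldehyde; 3 ethynyltrimethylsilane
Product: 5 (S)-1-[4-methoxy-3-(triisopropylsilyloxy)phenyl]-3-(trimethylsilyl)prop-2-yn-1-ol, via ethyl(trimethylsilylethynyl)zinc 4 (not isolated)
Conditions: Et2Zn, Cy2NH (cat.), Et2O, rt; then (R)-BINOL (cat.), Ti(OiPr)4 (substoichiometric), then 2, rt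
Reagents that add atoms: none
Why: Catalytic enantioselective alkynylzinc addition to an aromatic aldehyde under BINOL–Ti(OiPr)4 control, in which the (R)-BINOL complex should deliver the alkynyl group to the Re face and thus set the carbinol centre as S, the arrangement opposite to that required at C2 because step 6 inverts it.

Step 3
Reactants: 6 3,5-dimethoxyphenol; 7 3-chloro-3-methylbut-1-yne
Product: 8 1,3-dimethoxy-5-[(2-methylbut-3-yn-2-yl)oxy]benzene
Conditions: CuCl2·2H2O (cat.), DBU, MeCN, 0 °C
Reagents that add atoms: none
Why: Copper-catalysed O-propargylation of a phenol with a tertiary propargylic chloride, proceeding through a copper acetylide that ionises to an allenylidene-type electrophile, is the standard entry to aryl 1,1-dimethylpropargyl ethers and is selective for oxygen.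

Step 4
Reactants: 8 1,3-dimethoxy-5-[(2-methylbut-3-yn-2-yl)oxy]benzene
Product: 9 1,3-dimethoxy-5-[(2-methylbut-3-en-2-yl)oxy]benzene
Conditions: H2 (1 atm), Pd/CaCO3 poisoned with Pb(OAc)2 (Lindlar catalyst), quinoline, EtOAc, rt
Reagents that add atoms: none
Why: Lindlar semihydrogenation stops the terminal alkyne at the alkene and leaves the aryl ether and the arene untouched.

Step 5
Reactants: 9 1,3-dimethoxy-5-[(2-methylbut-3-en-2-yl)oxy]benzene
Product: 10 3,5-dimethoxy-2-prenylphenol
Conditions: xylenes, 130 °C
Reagents that add atoms: none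
Why: Aromatic Claisen rearrangement ([3,3]) of the 1,1-dimethylallyl ether transposes the allyl unit to an ortho carbon as a prenyl group, and since the two ortho positions of the symmetric ring are equivalent and unsubstituted, rearomatisation should give one ortho-prenylphenol.

Step 6
Reactants: 5 (S)-1-[4-methoxy-3-(triisopropylsilyloxy)phenyl]-3-(trimethylsilyl)prop-2-yn-1-ol; 10 3,5-dimethoxy-2-prenylphenol
Product: 11 (R)-{3-(3,5-dimethoxy-2-prenylphenoxy)-3-[4-methoxy-3-(triisopropylsilyloxy)phenyl]prop-1-yn-1-yl}trimethylsilane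
Conditions: PPh3, DIAD, PhMe, −20 °C → rt
Reagents that add atoms: none
Why: Mitsunobu etherification, in which the phenoxide of 10 displaces the activated carbinol oxygen by SN2 with inversion, so the S alcohol gives the ether with the spatial arrangement of C2 of the target (letter R because the silylalkynyl group outranks aryl), while the non-polar solvent and low temperature restrain ionisation of the anisyl-type carbinol and the trimethylsilyl cap disfavours SN2′ attack at the alkyne terminus.

Step 7
Reactants: 11 (R)-{3-(3,5-dimethoxy-2-prenylphenoxy)-3-[4-methoxy-3-(triisopropylsilyloxy)phenyl]prop-1-yn-1-yl}trimethylsilane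
Product: 12 (S)-{5-[1-(3,5-dimethoxy-2-prenylphenoxy)prop-2-yn-1-yl]-2-methoxyphenoxy}triisopropylsilane
Conditions: K2CO3 (cat.), MeOH–THF, 0 °C
Reagents that add atoms: none
Why: Base-catalysed methanolysis of the alkynyl C–SiMe3 bond is much faster than attack at the hindered aryl O–Si(i-Pr)3 bond and does not touch C2, whose letter becomes S only because aryl now outranks ethynyl.

Step 8
Reactants: 12 (S)-{5-[1-(3,5-dimethoxy-2-prenylphenoxy)prop-2-yn-1-yl]-2-methoxyphenoxy}triisopropylsilane
Product: 15 (R)-triisopropyl({3-(3,5-dimethoxy-2-prenylphenoxy)-3-[4-methoxy-3-(triisopropylsilyloxy)phenyl]prop-1-yn-1-yl}oxy)silane, via lithium acetylide 13 (not isolated), via lithium ynolate 14 (not isolated)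
Conditions: n-BuLi, THF, −78 °C; LiOOt-Bu (from t-BuOOH and LiN(SiMe3)2), −78 → 0 °C; TIPSOTf, −78 → 0 °C
Reagents that add atoms: tert-butyl hydroperoxide (used as LiOOt-Bu), CC(C)(C)OO; triisopropylsilyl trifluoromethanesulfonate (TIPSOTf), CC(C)[Si](OS(=O)(=O)C(F)(F)F)(C(C)C)C(C)C
Why: Electrophilic oxygenation of the lithium acetylide by the oxenoid LiOOt-Bu should give the lithium ynolate with loss of LiOt-Bu, which the bulky silyl triflate traps on oxygen as the chromatographically stable triisopropylsilyl ynol ether, while n-BuLi at −78 °C removes only the acetylenic proton so that C2 keeps its configuration.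

Step 9
Reactants: 15 (R)-triisopropyl({3-(3,5-dimethoxy-2-prenylphenoxy)-3-[4-methoxy-3-(triisopropylsilyloxy)phenyl]prop-1-yn-1-yl}oxy)silane
Product: 17 (S)-5,7-dimethoxy-2-[4-methoxy-3-(triisopropylsilyloxy)phenyl]-8-prenyl-4-(triisopropylsilyloxy)-2H-chromene, via silyl ketenium ion 16 (not isolated)
Conditions: HNTf2 (5 mol%), 4 Å MS, CH2Cl2, −78 → −40 °C; then Et3N, −78 °C
Reagents that add atoms: none
Why: HNTf2 protonates C3, the nucleophilic β-carbon of the ynol ether, to give silyl ketenium ion 16, whose digonal C4 is attacked by C4a of ring A; loss of the C4a proton rearomatises ring A, returns the acid and leaves the C3=C4 enol silane. The closest known reaction type is the Brønsted acid-promoted carbocyclisation of arene-tethered siloxyalkynes to tetralone enol silanes, used here with O1 as a tether atom. Ring C closes as a six-membered ring by in-plane attack on the C4=O π bond of the ketenium ion (6-exo-dig with respect to that bond, C3=C4 remaining endocyclic), which is the geometry of an intramolecular Friedel–Crafts acylation. No stereocentre is created; C2 is a spectator that keeps its arrangement provided the C2–O1 bond is not ionised, and its letter returns to S because aryl outranks C3 in 17. Site selectivity rests on the substrate: C4a is the only carbon ortho to O1 that bears hydrogen (C8 carries the prenyl group), it is activated by O1, the C5 methoxy and the C7 methoxy, C6 cannot reach C4, and ring B could only close a five-membered ring through a carbon activated by one silyloxy group. Chemoselectivity rests on the ynol ether being by far the most basic π system, so that a few mol% of acid at low temperature should protonate it before the prenyl alkene or O1, and premature protodesilylation of the enol silane would only give the C4 ketone that step 10 forms anyway.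

Step 10
Reactants: 17 (S)-5,7-dimethoxy-2-[4-methoxy-3-(triisopropylsilyloxy)phenyl]-8-prenyl-4-(triisopropylsilyloxy)-2H-chromene
Product: 18 (S)-2-(3-hydroxy-4-methoxyphenyl)-5,7-dimethoxy-8-prenylchroman-4-one (CNP0403319.1)
Conditions: Bu4NF, AcOH, THF, 0 °C → rt
Reagents that add atoms: none
Why: Fluoride-induced desilylation cleaves the enol silane and the aryl silyl ether in one operation and the enol ketonises by protonation at C3 (a methylene, so no stereocentre arises), while the acetic acid buffer protonates the incipient enolate and phenoxide before O1 can be expelled by β-elimination, which would open ring C and racemise C2.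

**Compound list**

1 | isovanillin (3-hydroxy-4-methoxybenzaldehyde) | COc1ccc(C=O)cc1O | starting material
2 | 4-methoxy-3-(triisopropylsilyloxy)benzaldehyde | COc1ccc(C=O)cc1O[Si](C(C)C)(C(C)C)C(C)C | intermediate
3 | ethynyltrimethylsilane | C#C[Si](C)(C)C | starting material
4 | ethyl(trimethylsilylethynyl)zinc | CC[Zn]C#C[Si](C)(C)C | intermediate
5 | (S)-1-[4-methoxy-3-(triisopropylsilyloxy)phenyl]-3-(trimethylsilyl)prop-2-yn-1-ol | COc1ccc([C@H](O)C#C[Si](C)(C)C)cc1O[Si](C(C)C)(C(C)C)C(C)C | intermediate
6 | 3,5-dimethoxyphenol | COc1cc(O)cc(OC)c1 | starting material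
7 | 3-chloro-3-methylbut-1-yne | CC(C)(Cl)C#C | starting material
8 | 1,3-dimethoxy-5-[(2-methylbut-3-yn-2-yl)oxy]benzene | COc1cc(OC)cc(OC(C)(C)C#C)c1 | intermediate
9 | 1,3-dimethoxy-5-[(2-methylbut-3-en-2-yl)oxy]benzene | COc1cc(OC)cc(OC(C)(C)C=C)c1 | intermediate
10 | 3,5-dimethoxy-2-(3-methylbut-2-en-1-yl)phenol | COc1cc(O)c(CC=C(C)C)c(OC)c1 | intermediate
11 | (R)-{3-(3,5-dimethoxy-2-prenylphenoxy)-3-[4-methoxy-3-(triisopropylsilyloxy)phenyl]prop-1-yn-1-yl}trimethylsilane | COc1ccc([C@@H](Oc2cc(OC)cc(OC)c2CC=C(C)C)C#C[Si](C)(C)C)cc1O[Si](C(C)C)(C(C)C)C(C)C | intermediate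
12 | (S)-{5-[1-(3,5-dimethoxy-2-prenylphenoxy)prop-2-yn-1-yl]-2-methoxyphenoxy}triisopropylsilane | COc1ccc([C@@H](Oc2cc(OC)cc(OC)c2CC=C(C)C)C#C)cc1O[Si](C(C)C)(C(C)C)C(C)C | intermediate
13 | lithium acetylide of 12 (terminal C–H replaced by C–Li, arrangement at C2 as in 12) | COc1ccc([C@@H](Oc2cc(OC)cc(OC)c2CC=C(C)C)C#C[Li])cc1O[Si](C(C)C)(C(C)C)C(C)C | intermediate
14 | lithium ynolate derived from 13 (C≡C–OLi, arrangement at C2 as in 12) | COc1ccc([C@@H](Oc2cc(OC)cc(OC)c2CC=C(C)C)C#CO[Li])cc1O[Si](C(C)C)(C(C)C)C(C)C | intermediate
15 | (R)-triisopropyl({3-(3,5-dimethoxy-2-prenylphenoxy)-3-[4-methoxy-3-(triisopropylsilyloxy)phenyl]prop-1-yn-1-yl}oxy)silane | COc1ccc([C@@H](Oc2cc(OC)cc(OC)c2CC=C(C)C)C#CO[Si](C(C)C)(C(C)C)C(C)C)cc1O[Si](C(C)C)(C(C)C)C(C)C | intermediate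
16 | silyl ketenium ion from C3-protonation of 15 (C3H=C4=O+–Si(i-Pr)3, arrangement at C2 as in 15) | COc1ccc([C@@H](Oc2cc(OC)cc(OC)c2CC=C(C)C)C=C=[O+][Si](C(C)C)(C(C)C)C(C)C)cc1O[Si](C(C)C)(C(C)C)C(C)C | intermediate
17 | (S)-5,7-dimethoxy-2-[4-methoxy-3-(triisopropylsilyloxy)phenyl]-8-prenyl-4-(triisopropylsilyloxy)-2H-chromene | COc1ccc([C@@H]2C=C(O[Si](C(C)C)(C(C)C)C(C)C)c3c(OC)cc(OC)c(CC=C(C)C)c3O2)cc1O[Si](C(C)C)(C(C)C)C(C)C | intermediate
18 | (S)-2-(3-hydroxy-4-methoxyphenyl)-5,7-dimethoxy-8-(3-methylbut-2-en-1-yl)chroman-4-one | COc1ccc([C@@H]2CC(=O)c3c(OC)cc(OC)c(CC=C(C)C)c3O2)cc1O | target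

**Step count.** Total: 10 steps. Longest linear sequence: 8 steps (steps 3–10, from 3,5-dimethoxyphenol).

**Steps most likely to fail**

Step 9. The acid may ionise the C2–O1 bond, which is benzylic to the para-methoxy ring and propargylic, faster than ring C closes. That would cost configuration at C2 or transfer the benzylic unit to carbon; protonation of the prenyl alkene is a second drain. The fallback sets out from 12 and comes back at 18. Ynolate 14, generated as in step 8, would be added to cold ethanolic HCl so that the ketene formed on C-protonation is captured by ethanol (the last stage of the Kowalski ester homologation), giving ethyl (S)-3-(3,5-dimethoxy-2-prenylphenoxy)-3-[4-methoxy-3-(triisopropylsilyloxy)phenyl]propanoate F1. Saponification (LiOH, THF–H2O, 0 °C) would give (S)-3-(3,5-dimethoxy-2-prenylphenoxy)-3-[4-methoxy-3-(triisopropylsilyloxy)phenyl]propanoic acid F2. TFAA in CH2Cl2 at 0 °C would then close ring C at C4a by intramolecular Friedel–Crafts acylation through the mixed anhydride, which a phloroglucinol triether should accept without strong acid, giving (S)-5,7-dimethoxy-2-[4-methoxy-3-(triisopropylsilyloxy)phenyl]-8-prenylchroman-4-one F3. Bu4NF/AcOH as in step 10 would give 18.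

Step 6. The alkoxyphosphonium intermediate may ionise to the anisyl-stabilised propargylic cation before the phenoxide attacks, eroding enantiomeric purity, and the ortho-substituted phenol may react slowly enough for elimination to compete. The fallback sets out from 2 and 10 and comes back at 12, replacing steps 2, 6 and 7. HC≡CMgBr (THF, 0 °C) would add to 2 to give racemic 1-[4-methoxy-3-(triisopropylsilyloxy)phenyl]prop-2-yn-1-ol F4, and Ac2O/Et3N/DMAP would give racemic 1-[4-methoxy-3-(triisopropylsilyloxy)phenyl]prop-2-yn-1-yl acetate F5. Copper-catalysed enantioconvergent propargylic etherification of F5 with phenol 10 (CuOTf·1/2C6H6, chiral pybox ligand, i-Pr2NEt, low temperature) would pass through a copper allenylidene and set C2 in the C–O bond-forming event, the ligand antipode being chosen to give 12. Oxygen versus carbon attack by the electron-rich phenol would have to be checked.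

Step 8. Oxygen transfer to the acetylide may be incomplete, the ynolate may expel the aryloxide from C2 on warming, or silylation may occur on carbon to give a silylketene. The fallback sets out from 12 and comes back at 18 without a siloxyalkyne. Anti-Markovnikov hydroboration of the terminal alkyne with Cy2BH (THF, 0 °C; the trisubstituted prenyl alkene should react far more slowly) and buffered oxidation (NaBO3·4H2O) would give (S)-3-(3,5-dimethoxy-2-prenylphenoxy)-3-[4-methoxy-3-(triisopropylsilyloxy)phenyl]propanal F6. Pinnick oxidation (NaClO2, NaH2PO4, 2-methylbut-2-ene, t-BuOH–H2O) would take it to acid F2, from which the Friedel–Crafts closure to F3 and the desilylation to 18 follow as in the fallback for step 9.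

Further compounds
F1 | step 9 | ethyl (S)-3-(3,5-dimethoxy-2-prenylphenoxy)-3-[4-methoxy-3-(triisopropylsilyloxy)phenyl]propanoate | COc1ccc([C@@H](Oc2cc(OC)cc(OC)c2CC=C(C)C)CC(=O)OCC)cc1O[Si](C(C)C)(C(C)C)C(C)C
F2 | step 9 | (S)-3-(3,5-dimethoxy-2-prenylphenoxy)-3-[4-methoxy-3-(triisopropylsilyloxy)phenyl]propanoic acid | COc1ccc([C@@H](Oc2cc(OC)cc(OC)c2CC=C(C)C)CC(=O)O)cc1O[Si](C(C)C)(C(C)C)C(C)C
F3 | step 9 | (S)-5,7-dimethoxy-2-[4-methoxy-3-(triisopropylsilyloxy)phenyl]-8-prenylchroman-4-one | COc1ccc([C@@H]2CC(=O)c3c(OC)cc(OC)c(CC=C(C)C)c3O2)cc1O[Si](C(C)C)(C(C)C)C(C)C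
F4 | step 6 | racemic 1-[4-methoxy-3-(triisopropylsilyloxy)phenyl]prop-2-yn-1-ol | COc1ccc(C(O)C#C)cc1O[Si](C(C)C)(C(C)C)C(C)C
F5 | step 6 | racemic 1-[4-methoxy-3-(triisopropylsilyloxy)phenyl]prop-2-yn-1-yl acetate | COc1ccc(C(OC(C)=O)C#C)cc1O[Si](C(C)C)(C(C)C)C(C)C
F6 | step 8 | (S)-3-(3,5-dimethoxy-2-prenylphenoxy)-3-[4-methoxy-3-(triisopropylsilyloxy)phenyl]propanal | COc1ccc([C@@H](Oc2cc(OC)cc(OC)c2CC=C(C)C)CC=O)cc1O[Si](C(C)C)(C(C)C)C(C)C
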